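Ring B is closed last across C9–C10 (drimane numbering), the bond between the two quaternary carbons. The route exploits that C10 is the β-carbon of a 2,6,6-trimethylcyclohexenyl ketone (ring A alkene C5=C10, carbonyl = future C6–O) and that C9 is an α-hydroxy-acid carbon. A Michael–Michael annulation is used: the methyl-ketone dienolate (C7) adds to a chiral (2S)-2-tert-butyl-5-ethylidene-1,3-dioxolan-4-one (C8, C9, C11, C12), and the resulting dioxolanone enolate, the true cyclisation precursor, closes onto C10. One operation thus forms ring B and both quaternary centres, their configuration relayed from the acetal carbon. Dehydrogenation, 6β-reduction, C12 oxidation, acylation and acetal hydrolysis follow.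

Key step: step 6

Remark: drimane numbering is used throughout (ring A: C1–C5, C10; ring B: C5–C10; C11 = carboxyl carbon on C9; C12 = formyl carbon on C8; α = the face opposite the C10 methyl group).
Assumption: the target is treated as the open hydroxy acid–aldehyde as drawn (its lactol tautomer is not addressed); β-cyclocitral, (S)-2-hydroxybutanoic acid, pivalaldehyde and (2E,4E,6E)-octa-2,4,6-trienoic acid are taken as purchasable.

Step 1
Reactants: 1 β-cyclocitral (2,6,6-trimethylcyclohex-1-ene-1-carbaldehyde)
Product: 2 rac-1-(2,6,6-trimethylcyclohex-1-en-1-yl)ethan-1-ol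
Conditions: MeMgBr, THF, 0 °C; aq. NH4Cl
Reagents that add atoms: methylmagnesium bromide, C[Mg]Br
Why: Grignard 1,2-addition to the hindered, non-enolisable enal should give the carbinol; its stereocentre is racemic and is destroyed in step 2.

Step 2
Reactants: 2 rac-1-(2,6,6-trimethylcyclohex-1-en-1-yl)ethan-1-ol
Product: 3 1-(2,6,6-trimethylcyclohex-1-en-1-yl)ethan-1-one
Conditions: Dess–Martin periodinane, CH2Cl2, rt
Reagents that add atoms: none
Why: Dess–Martin oxidation of the secondary allylic alcohol should give the methyl ketone, whose only α-hydrogens are those of the methyl group (future C7).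

Step 3
Reactants: 4 (S)-2-hydroxybutanoic acid
Product: 5 (2S,5S)-2-tert-butyl-5-ethyl-1,3-dioxolan-4-one (cis)
Conditions: pivalaldehyde, cat. TsOH, pentane, reflux (Dean–Stark); cis isomer purified by low-temperature crystallisation
Reagents that add atoms: pivalaldehyde, CC(C)(C)C=O
Why: Acid-catalysed acetalisation of the α-hydroxy acid should favour the cis-(2S,5S) isomer under thermodynamic control, fixing the acetal stereocentre that later controls C9 (self-regeneration of stereocentres).

Step 4
Reactants: 5 (2S,5S)-2-tert-butyl-5-ethyl-1,3-dioxolan-4-one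
Product: 6 (2R,5R)-5-bromo-2-tert-butyl-5-ethyl-1,3-dioxolan-4-one (Br trans to tert-butyl)
Conditions: NBS, cat. AIBN, PhCF3, reflux
Reagents that add atoms: N-bromosuccinimide, O=C1CCC(=O)N1Br
Why: Wohl–Ziegler-type radical bromination should occur at the captodative C5–H, bromine entering trans to tert-butyl and the acetal centre staying untouched.

Step 5
Reactants: 6 (2R,5R)-5-bromo-2-tert-butyl-5-ethyl-1,3-dioxolan-4-one
Product: 7 (2S,Z)-2-tert-butyl-5-ethylidene-1,3-dioxolan-4-one
Conditions: DBU, CH2Cl2, 0 °C to rt; Z isomer isolated by chromatography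
Reagents that add atoms: none
Why: E2 dehydrobromination should give the 5-alkylidene dioxolanone (a chiral 2-oxyacrylate equivalent); the Z isomer (methyl cis to the ring oxygen, away from the carbonyl) is expected as the thermodynamically preferred product.

Step 6
Reactants: 3 1-(2,6,6-trimethylcyclohex-1-en-1-yl)ethan-1-one, 7 (2S,Z)-2-tert-butyl-5-ethylidene-1,3-dioxolan-4-one
Product: 11 pivalaldehyde (2S)-acetal (1,3-dioxolan-4-one spiro at C9) of 9α-hydroxy-6-oxo-8βH-driman-11-oic acid (trans-decalin, 5α-H, 10β-CH3, 8α-CH3, C9–O α, C11 β, tert-butyl cis to C8), via lithium dienolate 8 (not isolated), via Michael-adduct lithium enolate 9 (not isolated), via cyclised lithium enolate 10 (not isolated)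
Conditions: LDA, THF, −78 °C; then 7, −78 to 0 °C; AcOH
Reagents that add atoms: none
Why: Kinetic deprotonation of 3 gives dienolate 8, which adds through C7 to C8 of 7 on the face opposite the tert-butyl group; the dioxolanone enolate 9 then attacks C10, the β-carbon of the cyclohexenyl ketone, forming C9–C10 and closing ring B, and enolate 10 should be protonated at C5 from the less shielded α face to the trans-fused ketone. The closest known reaction type is the double Michael (Michael-initiated ring closure, anionic [4+2]) annulation of cross-conjugated ketone dienolates with acrylates, together with the Michael chemistry of 2-tert-butyl-1,3-dioxolan-4-one enolates. Ring B, a six-membered carbocycle, is closed in the 6-endo-trig mode. C9 is controlled by the (2S)-acetal carbon, with C10 entering anti to tert-butyl; C10 is controlled by a chair-like transition state in which the C8 methyl (cis to the ring oxygen after addition of both carbons to the same face of the Z-alkene) stays equatorial and away from the C10 methyl, so the C9 oxygen becomes axial (α) and C11 equatorial (β, cis to the C10 methyl); the C8 centre is removed in step 7. The step needs 1,4- rather than 1,2-addition to the acylal carbonyl and closure faster than proton transfer, which low temperature, the soft lithium enolate and the reversibility of the first addition (only the adduct that can reach the chair closes) should secure.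

Step 7
Reactants: 11 spiro-dioxolanone ketone (6-oxo, 8α-CH3)
Product: 12 pivalaldehyde (2S)-acetal of 9α-hydroxy-6-oxodrim-7-en-11-oic acid (5α-H, 10β-CH3)
Conditions: IBX, DMSO/fluorobenzene, 75 °C
Reagents that add atoms: none
Why: IBX dehydrogenation of the ketone can only introduce the C7=C8 double bond because C5 has no β-hydrogen (C4 and C10 are quaternary); this also erases the C8 stereocentre.

Step 8
Reactants: 12 6-oxodrim-7-ene acetal
Product: 13 pivalaldehyde (2S)-acetal of 6β,9α-dihydroxydrim-7-en-11-oic acid (6β-OH axial)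
Conditions: NaBH4, CeCl3·7H2O, MeOH/THF, −78 °C
Reagents that add atoms: none
Why: Luche 1,2-reduction should deliver hydride to the α face of C6, because the β face is shielded by the 1,3-diaxial C10 and C4β methyl groups, giving the axial 6β-alcohol.

Step 9
Reactants: 13 6β-hydroxydrim-7-ene acetal
Product: 14 pivalaldehyde (2S)-acetal of 6β,9α-dihydroxy-12-oxodrim-7-en-11-oic acid
Conditions: SeO2, 1,4-dioxane, 80 °C
Reagents that add atoms: selenium dioxide, O=[Se]=O
Why: Riley allylic oxidation should act at the more substituted alkene terminus C8, whose only allylic hydrogens are those of the C12 methyl (C9 is quaternary), giving the enal.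

Step 10
Reactants: 14 6β-hydroxy-12-oxodrim-7-ene acetal, 15 (2E,4E,6E)-octa-2,4,6-trienoic acid
Product: 17 pivalaldehyde (2S)-acetal of 9α-hydroxy-6β-[(2E,4E,6E)-octa-2,4,6-trienoyloxy]-12-oxodrim-7-en-11-oic acid, via (2E,4E,6E)-octa-2,4,6-trienoic 2,4,6-trichlorobenzoic anhydride 16 (not isolated)
Conditions: 15, 2,4,6-trichlorobenzoyl chloride, Et3N, THF, rt; then 14, DMAP, toluene, 60 °C
Reagents that add atoms: none
Why: Yamaguchi esterification via the mixed anhydride should acylate the hindered axial 6β-OH with retention at C6; the C9 oxygen and C11 are masked in the acetal, so no other hydroxyl competes.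

Step 11
Reactants: 17 trienoate acetal
Product: 18 ustusoic acid B
Conditions: 2 M aq. HCl, THF, rt to 40 °C
Reagents that add atoms: water, O
Why: Acid-catalysed hydrolysis of the acylal (cleavage at the acetal carbon, remote from the hindered C9/C10 region) should release pivalaldehyde and unmask the tertiary 9α-OH and the C11 acid without touching the trienoate ester or the enal.

Compound list
1 | β-cyclocitral (2,6,6-trimethylcyclohex-1-ene-1-carbaldehyde) | CC1=C(C=O)C(C)(C)CCC1 | starting material
2 | rac-1-(2,6,6-trimethylcyclohex-1-en-1-yl)ethan-1-ol | CC(O)C1=C(C)CCCC1(C)C | intermediate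
3 | 1-(2,6,6-trimethylcyclohex-1-en-1-yl)ethan-1-one | CC(=O)C1=C(C)CCCC1(C)C | intermediate
4 | (S)-2-hydroxybutanoic acid | CC[C@H](O)C(=O)O | starting material
5 | (2S,5S)-2-tert-butyl-5-ethyl-1,3-dioxolan-4-one | CC[C@@H]1O[C@H](C(C)(C)C)OC1=O | intermediate
6 | (2R,5R)-5-bromo-2-tert-butyl-5-ethyl-1,3-dioxolan-4-one | CC[C@]1(Br)O[C@H](C(C)(C)C)OC1=O | intermediate
7 | (2S,Z)-2-tert-butyl-5-ethylidene-1,3-dioxolan-4-one | C/C=C1\O[C@H](C(C)(C)C)OC1=O | intermediate
8 | lithium 1-(2,6,6-trimethylcyclohex-1-en-1-yl)ethen-1-olate (kinetic dienolate of 3) | C=C(O[Li])C1=C(C)CCCC1(C)C | intermediate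
9 | Michael adduct, lithium enolate of the dioxolanone (C7–C8 bond formed, ring B still open) | CC1=C(C(=O)C[C@@H](C)C2=C(O[Li])O[C@@H](C(C)(C)C)O2)C(C)(C)CCC1 | intermediate
10 | cyclised lithium enolate (C5=C6–OLi) of 11 | [Li]OC1=C2C(C)(C)CCC[C@]2(C)[C@]3(O[C@H](C(C)(C)C)OC3=O)[C@H](C)C1 | intermediate
11 | pivalaldehyde (2S)-acetal of 9α-hydroxy-6-oxo-8βH-driman-11-oic acid (5α-H, 10β-CH3, 8α-CH3) | O=C1C[C@@H](C)[C@@]3(O[C@H](C(C)(C)C)OC3=O)[C@@]2(C)CCCC(C)(C)[C@H]12 | intermediate
12 | pivalaldehyde (2S)-acetal of 9α-hydroxy-6-oxodrim-7-en-11-oic acid | O=C1C=C(C)[C@@]3(O[C@H](C(C)(C)C)OC3=O)[C@@]2(C)CCCC(C)(C)[C@H]12 | intermediate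
13 | pivalaldehyde (2S)-acetal of 6β,9α-dihydroxydrim-7-en-11-oic acid | O[C@@H]1C=C(C)[C@@]3(O[C@H](C(C)(C)C)OC3=O)[C@@]2(C)CCCC(C)(C)[C@H]12 | intermediate
14 | pivalaldehyde (2S)-acetal of 6β,9α-dihydroxy-12-oxodrim-7-en-11-oic acid | O[C@@H]1C=C(C=O)[C@@]3(O[C@H](C(C)(C)C)OC3=O)[C@@]2(C)CCCC(C)(C)[C@H]12 | intermediate
15 | (2E,4E,6E)-octa-2,4,6-trienoic acid | C/C=C/C=C/C=C/C(=O)O | starting material
16 | (2E,4E,6E)-octa-2,4,6-trienoic 2,4,6-trichlorobenzoic anhydride | C/C=C/C=C/C=C/C(=O)OC(=O)c1c(Cl)cc(Cl)cc1Cl | intermediate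
17 | pivalaldehyde (2S)-acetal of 9α-hydroxy-6β-[(2E,4E,6E)-octa-2,4,6-trienoyloxy]-12-oxodrim-7-en-11-oic acid | C/C=C/C=C/C=C/C(=O)O[C@@H]1C=C(C=O)[C@@]3(O[C@H](C(C)(C)C)OC3=O)[C@@]2(C)CCCC(C)(C)[C@H]12 | intermediate
18 | ustusoic acid B | C/C=C/C=C/C=C/C(=O)O[C@@H]1C=C(C=O)[C@](O)(C(=O)O)[C@@]2(C)CCCC(C)(C)[C@H]12 | target

Total step count: 11. Longest linear sequence: 9 steps (4 to 18 through steps 3–11).

Steps most likely to fail

1. Step 6 (Michael–Michael annulation). The sequence may stall after the first conjugate addition, because closure onto the twisted, fully substituted C10 could be slower than proton transfer to the ketone α-position or thermal fragmentation of the dioxolanone enolate; weak facial control at C8 would also erode the diastereoselectivity. Fallback (concerted cycloaddition instead of stepwise anionic closure): ketone 3 would be converted with LDA/TMSCl into 1-[1-(trimethylsilyloxy)vinyl]-2,6,6-trimethylcyclohex-1-ene F1. A thermal or high-pressure Diels–Alder reaction of this diene with 7 (toluene, 110 °C, sealed tube, or about 12 kbar in CH2Cl2) should add anti to tert-butyl with the lactone carbonyl exo and give the C5=C6 trimethylsilyl enol ether of 11 F2. Desilylation (TBAF, AcOH, THF) would return to the route at ketone 11.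

2. Step 9 (allylic oxidation). The free C6 allylic carbinol may be oxidised competitively to the enone, or the oxidation may stop at the C12 alcohol stage. Fallback (oxidise C12 before the carbinol exists): enone 12 would be oxidised with SeO2 (dioxane, 80 °C) at its γ-methyl group to the pivalaldehyde (2S)-acetal of 9α-hydroxy-6,12-dioxodrim-7-en-11-oic acid F3. Both carbonyl groups would then be reduced under Luche conditions to the pivalaldehyde (2S)-acetal of 6β,9α,12-trihydroxydrim-7-en-11-oic acid F4, and the primary allylic alcohol oxidised chemoselectively with TEMPO/PhI(OAc)2 to rejoin the route at 14.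

3. Step 11 (acetal hydrolysis). Acylal cleavage may be too slow at an acidity that the trienoate ester tolerates, so that ester hydrolysis or acyl migration competes. Fallback (unmask before acylation and carry a temporary allyl ester): 14 would be opened with K2CO3 in allyl alcohol to allyl 6β,9α-dihydroxy-12-oxodrim-7-en-11-oate F5. Its secondary 6β-OH would be acylated selectively over the tertiary 9α-OH with 15 under the conditions of step 10 to give allyl 9α-hydroxy-6β-[(2E,4E,6E)-octa-2,4,6-trienoyloxy]-12-oxodrim-7-en-11-oate F6, and the allyl ester removed with Pd(PPh3)4/PhSiH3 to give 18 directly.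

Further compounds
F1 | step 6 | 1-[1-(trimethylsilyloxy)vinyl]-2,6,6-trimethylcyclohex-1-ene | C=C(O[Si](C)(C)C)C1=C(C)CCCC1(C)C
F2 | step 6 | C5=C6 trimethylsilyl enol ether of 11 | C[Si](C)(C)OC1=C2C(C)(C)CCC[C@]2(C)[C@]3(O[C@H](C(C)(C)C)OC3=O)[C@H](C)C1
F3 | step 9 | pivalaldehyde (2S)-acetal of 9α-hydroxy-6,12-dioxodrim-7-en-11-oic acid | O=C1C=C(C=O)[C@@]3(O[C@H](C(C)(C)C)OC3=O)[C@@]2(C)CCCC(C)(C)[C@H]12
F4 | step 9 | pivalaldehyde (2S)-acetal of 6β,9α,12-trihydroxydrim-7-en-11-oic acid | O[C@@H]1C=C(CO)[C@@]3(O[C@H](C(C)(C)C)OC3=O)[C@@]2(C)CCCC(C)(C)[C@H]12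
F5 | step 11 | allyl 6β,9α-dihydroxy-12-oxodrim-7-en-11-oate | O[C@@H]1C=C(C=O)[C@](O)(C(=O)OCC=C)[C@@]2(C)CCCC(C)(C)[C@H]12
F6 | step 11 | allyl 9α-hydroxy-6β-[(2E,4E,6E)-octa-2,4,6-trienoyloxy]-12-oxodrim-7-en-11-oate | C/C=C/C=C/C=C/C(=O)O[C@@H]1C=C(C=O)[C@](O)(C(=O)OCC=C)[C@@]2(C)CCCC(C)(C)[C@H]12
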